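**Strategy**

Locants follow carotenoid numbering: ring C1 (CMe2), C2–C4 (CH2), C5 (C(Me)OH), C6 (carbinol carrying the chain). Everything rests on cutting ring bond C1–C2 with C6 read as a latent ketone: the feature exploited is that quaternary C1 lies alpha to C6 and is followed by three plain methylenes. The precursor is an acyclic cross-conjugated hydroxy dienone, its C5 carbinol taken from (S)-lactic acid. Metal-hydride hydrogen atom transfer to its methacryloyl CH2 makes the second C1 methyl and a tertiary alpha-keto radical, which closes 6-endo onto the allyl terminus. One operation gives the ring, quaternary C1 and the hydroxy ketone for chelation-controlled chain attachment and C15 + C10 Wittig assembly.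

Key step: step 5

Remark: chain locants continue the carotenoid numbering (C7–C15, then C15'–C12' ending at the carboxyl carbon); compounds 10 and 15 are assumed to be commercially available.

**Route**

Step 1
Reactants: 1 (S)-lactic acid
Product: 2 (2S,5S)-2-tert-butyl-5-methyl-1,3-dioxolan-4-one
Conditions: pivalaldehyde, TsOH·H2O (cat.), H2SO4 (cat.), pentane, reflux, Dean–Stark; recrystallisation from Et2O/pentane, −78 °C
Reagents that add atoms: pivalaldehyde, CC(C)(C)C=O
Why: Acid-catalysed acetalisation of the alpha-hydroxy acid is reversible, so the new acetal carbon should settle under thermodynamic control mainly into the cis isomer (tert-butyl and methyl on the same face), which is purified by crystallisation, while the lactic acid stereocentre is not touched.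

Step 2
Reactants: 2 (2S,5S)-2-tert-butyl-5-methyl-1,3-dioxolan-4-one; 3 allyl bromide
Product: 5 (2S,5R)-2-tert-butyl-5-methyl-5-(prop-2-en-1-yl)-1,3-dioxolan-4-one, via lithium enolate 4 (not isolated)
Conditions: LDA (1.1 equiv), THF, −78 °C; then 3 (1.5 equiv), −78 → −30 °C
Reagents that add atoms: none
Why: Enolate alkylation under self-regeneration of stereocentres: deprotonation erases the lactate centre, the surviving tert-butyl acetal centre shields one face, and allyl bromide should enter anti to tert-butyl, which sets the quaternary carbinol carbon (later C5) as R.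

Step 3
Reactants: 5 (2S,5R)-2-tert-butyl-5-methyl-5-(prop-2-en-1-yl)-1,3-dioxolan-4-one
Product: 6 (2R)-2-hydroxy-N-methoxy-N,2-dimethylpent-4-enamide
Conditions: MeNHOMe·HCl (3 equiv), i-PrMgCl (6 equiv), THF, −20 → 0 °C
Reagents that add atoms: N,O-dimethylhydroxylamine hydrochloride, CNOC.Cl
Why: Weinreb amide formation by aminolysis of the activated lactone carbonyl with the chloromagnesium amide; the ring-opened hemiacetal alkoxide loses pivalaldehyde and the quaternary stereocentre is not involved.

Step 4
Reactants: 6 (2R)-2-hydroxy-N-methoxy-N,2-dimethylpent-4-enamide; 7 isopropenylmagnesium bromide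
Product: 8 (4R)-4-hydroxy-2,4-dimethylhepta-1,6-dien-3-one
Conditions: 7 (3 equiv), THF, 0 °C → rt; inverse quench into cold 1 M HCl
Reagents that add atoms: none
Why: Weinreb ketone synthesis: after deprotonation of the hydroxyl a second equivalent adds once, and the chelated tetrahedral intermediate should survive until the acidic inverse quench, which also keeps the liberated amine protonated so that it cannot add to the new enone.

Step 5
Reactants: 8 (4R)-4-hydroxy-2,4-dimethylhepta-1,6-dien-3-one
Product: 9 (2R)-2-hydroxy-2,6,6-trimethylcyclohexan-1-one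
Conditions: Mn(dpm)3 [tris(2,2,6,6-tetramethylheptane-3,5-dionato)manganese] (10 mol %), PhSiH3 (1.5 equiv, syringe pump), degassed i-PrOH, 0.01 M, 23 °C, argon; then 1 M HCl work-up
Reagents that add atoms: none
Why: An Mn–H species formed from Mn(dpm)3, PhSiH3 and i-PrOH should transfer a hydrogen atom to the terminal CH2 of the conjugated 1,1-disubstituted alkene, creating the second methyl on C1 and a tertiary alpha-keto radical at C1, which adds to the terminal carbon (C2) of the allyl group before the resulting secondary C3 radical is reduced by a second hydrogen transfer. The closest known reaction types are the Mukaiyama-type metal-hydride conjugate reduction of enones, hydrogen-atom-transfer-initiated reductive cyclisation of 2-substituted acrylates onto pendant alkenes, and the tin hydride cyclisation of 2-oxohex-5-enyl radicals. The cyclohexanone ring closes in the 6-endo-trig mode, expected to beat 5-exo because the carbonyl carbon lies inside the forming ring, the radical is tertiary and electrophilic, the alkene terminus is unsubstituted and the fully substituted C5 helps folding (Thorpe–Ingold effect). No stereocentre is formed (C1 ends with two methyl groups), and the C5 carbinol, which has no alpha hydrogen and takes no part in the radical chemistry, keeps its R configuration. The step needs hydrogen transfer to the enone alkene rather than to the isolated vinyl group, secured by conjugation and 1,1-disubstitution (stabilised tertiary radical against secondary alkyl radical) and by leaving out the peroxide co-oxidant that unactivated alkenes require, and it needs ring closure to outrun reduction of the first radical, secured by high dilution and slow silane addition.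

Step 6
Reactants: 9 (2R)-2-hydroxy-2,6,6-trimethylcyclohexan-1-one; 10 (2E)-3-methylpent-2-en-4-yn-1-ol
Product: 12 (1S,2R)-1-[(3E)-5-hydroxy-3-methylpent-3-en-1-yn-1-yl]-2,6,6-trimethylcyclohexane-1,2-diol, via dilithiated enynol 11 (not isolated)
Conditions: 10 (2.2 equiv), n-BuLi (4.4 equiv), THF, −78 → 0 °C; then 9, −78 °C → rt; aq. NH4Cl
Reagents that add atoms: none
Why: Acetylide 1,2-addition under chelation control (Cram chelate model): the ketone has no alpha hydrogen, its lithium alkoxide ties the C5 oxygen to the carbonyl oxygen so that this oxygen sits equatorial and the C5 methyl axial, and the slim acetylide should then attack axially, anti to the two axial alpha-methyl groups and on the face of the C5 oxygen, setting C6 with the chain cis to the C5 hydroxyl (trans-diol).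

Step 7
Reactants: 12 (1S,2R)-1-[(3E)-5-hydroxy-3-methylpent-3-en-1-yn-1-yl]-2,6,6-trimethylcyclohexane-1,2-diol
Product: 13 (1R,2R)-1-[(1E,3E)-5-hydroxy-3-methylpenta-1,3-dien-1-yl]-2,6,6-trimethylcyclohexane-1,2-diol
Conditions: LiAlH4 (4 equiv), THF, 0 °C → reflux; aq. KNaC4H4O6 work-up
Reagents that add atoms: none
Why: Hydroxyl-directed trans-hydroalumination of the propargylic alkoxide followed by protonolysis should give only the E alkene at C7=C8 and leave the C9=C10 alkene and both carbinol centres unchanged (the descriptor at C6 changes only because the CIP priorities change).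

Step 8
Reactants: 13 (1R,2R)-1-[(1E,3E)-5-hydroxy-3-methylpenta-1,3-dien-1-yl]-2,6,6-trimethylcyclohexane-1,2-diol
Product: 14 {(2E,4E)-5-[(1R,2R)-1,2-dihydroxy-2,6,6-trimethylcyclohexyl]-3-methylpenta-2,4-dien-1-yl}triphenylphosphonium bromide
Conditions: Ph3P·HBr (1.05 equiv), MeOH, 0 °C → rt
Reagents that add atoms: triphenylphosphine hydrobromide, [Br-].[PH+](c1ccccc1)(c1ccccc1)c1ccccc1
Why: Phosphonium salt formation from an allylic alcohol: under the weakly acidic conditions only the primary allylic hydroxyl should ionise (the C6 hydroxyl is deactivated by the neighbouring C5 oxygen) and the phosphine captures the delocalised cation at the unhindered terminus with the E,E-diene retained.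

Step 9
Reactants: 14 {(2E,4E)-5-[(1R,2R)-1,2-dihydroxy-2,6,6-trimethylcyclohexyl]-3-methylpenta-2,4-dien-1-yl}triphenylphosphonium bromide; 15 (2E,4E,6E)-2,7-dimethylocta-2,4,6-trienedial
Product: 18 (2E,4E,6E,8E,10E,12E)-13-[(1R,2R)-1,2-dihydroxy-2,6,6-trimethylcyclohexyl]-2,7,11-trimethyltrideca-2,4,6,8,10,12-hexaenal, via phosphonium ylide 16 (not isolated), via 8Z aldehyde isomer 17 (not isolated)
Conditions: 15 (2.5 equiv), NaOMe, MeOH/CH2Cl2, −10 °C → rt; then I2 (cat.), CH2Cl2/hexane, rt, daylight
Reagents that add atoms: none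
Why: Wittig olefination of the semistabilised allylic ylide with one aldehyde group of the symmetric dialdehyde used in excess (statistical mono-olefination), followed by iodine-catalysed equilibration of the new C11=C12 bond, should deliver the thermodynamically favoured all-E polyene.

Step 10
Reactants: 18 (2E,4E,6E,8E,10E,12E)-13-[(1R,2R)-1,2-dihydroxy-2,6,6-trimethylcyclohexyl]-2,7,11-trimethyltrideca-2,4,6,8,10,12-hexaenal
Product: 19 (2E,4E,6E,8E,10E,12E)-13-[(1R,2R)-1,2-dihydroxy-2,6,6-trimethylcyclohexyl]-2,7,11-trimethyltrideca-2,4,6,8,10,12-hexaenoic acid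
Conditions: NaClO2, NaH2PO4, 2-methyl-2-butene (large excess), t-BuOH/THF/H2O, 0 °C → rt, dark
Reagents that add atoms: sodium chlorite, [Na+].[O-]Cl=O
Why: Pinnick oxidation should convert the conjugated aldehyde into the acid without touching the polyene because 2-methyl-2-butene scavenges the hypochlorous acid formed, and the tertiary diol is inert.

**Compound list**

1 | (S)-lactic acid | C[C@H](O)C(=O)O | starting material
2 | (2S,5S)-2-tert-butyl-5-methyl-1,3-dioxolan-4-one | C[C@@H]1O[C@H](C(C)(C)C)OC1=O | intermediate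
3 | allyl bromide | C=CCBr | starting material
4 | lithium (2S)-2-tert-butyl-5-methyl-1,3-dioxol-4-olate (enolate of 2) | CC1=C([O-])O[C@@H](C(C)(C)C)O1.[Li+] | intermediate
5 | (2S,5R)-2-tert-butyl-5-methyl-5-(prop-2-en-1-yl)-1,3-dioxolan-4-one | C[C@]1(CC=C)O[C@H](C(C)(C)C)OC1=O | intermediate
6 | (2R)-2-hydroxy-N-methoxy-N,2-dimethylpent-4-enamide | C=CC[C@@](C)(O)C(=O)N(C)OC | intermediate
7 | isopropenylmagnesium bromide | C=C(C)[Mg]Br | starting material
8 | (4R)-4-hydroxy-2,4-dimethylhepta-1,6-dien-3-one | C=CC[C@@](C)(O)C(=O)C(C)=C | intermediate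
9 | (2R)-2-hydroxy-2,6,6-trimethylcyclohexan-1-one | O=C1C(C)(C)CCC[C@@]1(C)O | intermediate
10 | (2E)-3-methylpent-2-en-4-yn-1-ol | OC/C=C(\C)C#C | starting material
11 | dilithium salt of 10 (alkoxide and acetylide) | [Li+].[Li+].[O-]C/C=C(\C)C#[C-] | intermediate
12 | (1S,2R)-1-[(3E)-5-hydroxy-3-methylpent-3-en-1-yn-1-yl]-2,6,6-trimethylcyclohexane-1,2-diol | OC/C=C(C)/C#C[C@@]1(O)C(C)(C)CCC[C@@]1(C)O | intermediate
13 | (1R,2R)-1-[(1E,3E)-5-hydroxy-3-methylpenta-1,3-dien-1-yl]-2,6,6-trimethylcyclohexane-1,2-diol | OC/C=C(C)/C=C/[C@@]1(O)C(C)(C)CCC[C@@]1(C)O | intermediate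
14 | {(2E,4E)-5-[(1R,2R)-1,2-dihydroxy-2,6,6-trimethylcyclohexyl]-3-methylpenta-2,4-dien-1-yl}triphenylphosphonium bromide | [Br-].c1ccccc1[P+](c1ccccc1)(c1ccccc1)C/C=C(C)/C=C/[C@@]1(O)C(C)(C)CCC[C@@]1(C)O | intermediate
15 | (2E,4E,6E)-2,7-dimethylocta-2,4,6-trienedial | O=C/C(C)=C/C=C/C=C(\C)C=O | starting material
16 | ylide of 14 | c1ccccc1[P+](c1ccccc1)(c1ccccc1)[CH-]/C=C(C)/C=C/[C@@]1(O)C(C)(C)CCC[C@@]1(C)O | intermediate
17 | (2E,4E,6E,8Z,10E,12E)-13-[(1R,2R)-1,2-dihydroxy-2,6,6-trimethylcyclohexyl]-2,7,11-trimethyltrideca-2,4,6,8,10,12-hexaenal | CC(/C=C\C=C(C)\C=C\[C@@]1(O)C(C)(C)CCC[C@@]1(C)O)=C\C=C\C=C(/C)C=O | intermediate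
18 | (2E,4E,6E,8E,10E,12E)-13-[(1R,2R)-1,2-dihydroxy-2,6,6-trimethylcyclohexyl]-2,7,11-trimethyltrideca-2,4,6,8,10,12-hexaenal | CC(/C=C/C=C(C)/C=C/[C@@]1(O)C(C)(C)CCC[C@@]1(C)O)=C\C=C\C=C(/C)C=O | intermediate
19 | (2E,4E,6E,8E,10E,12E)-13-[(1R,2R)-1,2-dihydroxy-2,6,6-trimethylcyclohexyl]-2,7,11-trimethyltrideca-2,4,6,8,10,12-hexaenoic acid | CC(/C=C/C=C(C)/C=C/[C@@]1(O)C(C)(C)CCC[C@@]1(C)O)=C\C=C\C=C(/C)C(=O)O | target

**Step count**

Total step count: 10. Longest linear sequence: 10 steps (1 → 19).

**Steps most likely to fail**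

Step 5 (key step). The hydrogen atom may be delivered to the isolated vinyl group instead of the enone, the C1 radical may be reduced before it closes the ring, or closure may go 5-exo. The fallback forms the same bond by a polar 6-(enolendo)-exo-tet enolate alkylation; it sets out from 6 and comes back at 9. TESOTf and 2,6-lutidine (CH2Cl2, 0 °C) should protect the tertiary hydroxyl, which would otherwise close a tetrahydrofuran later, and give (2R)-N-methoxy-N,2-dimethyl-2-(triethylsilyloxy)pent-4-enamide F1. i-PrMgCl (THF, 0 °C → rt) should then give (4R)-2,4-dimethyl-4-(triethylsilyloxy)hept-6-en-3-one F2. Hydroboration with 9-BBN followed by NaBO3 oxidation should give (4R)-7-hydroxy-2,4-dimethyl-4-(triethylsilyloxy)heptan-3-one F3, and I2, PPh3 and imidazole should give (4R)-7-iodo-2,4-dimethyl-4-(triethylsilyloxy)heptan-3-one F4. LDA (THF, −78 → 0 °C) can deprotonate only the isopropyl methine, and the enolate should alkylate at carbon to give (2R)-2,6,6-trimethyl-2-(triethylsilyloxy)cyclohexan-1-one F5. TBAF (THF) should release 9.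

Step 6. Facial selectivity may be poor if the addition runs through the unchelated chair with the C5 oxygen axial, which would give the cis-diol. The fallback replaces external attack on a chelate by covalent tethering and intramolecular delivery; it sets out from 9 and 10 and comes back at 12. TBSCl and imidazole (CH2Cl2) should give tert-butyldimethyl{[(2E)-3-methylpent-2-en-4-yn-1-yl]oxy}silane F6. Lithiation (n-BuLi, THF, −78 °C) and transmetalation with ClTi(OiPr)3 should give the alkynyltitanium triisopropoxide F7. Added 9 should exchange one isopropoxide for its C5 oxygen and form the tethered titanate F8. From F8 the alkynyl group can reach the C6 carbonyl only through a five-membered cyclic transition state on the face of the C5 oxygen, which should give, after hydrolysis, (1S,2R)-1-[(3E)-5-(tert-butyldimethylsilyloxy)-3-methylpent-3-en-1-yn-1-yl]-2,6,6-trimethylcyclohexane-1,2-diol F9. TBAF (THF) should give 12.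

Step 8. The tertiary allylic C6 hydroxyl may ionise under the acidic conditions, leading to elimination, allylic transposition or ring-contracting rearrangement. The fallback avoids any cation and changes the olefination to a Horner–Wadsworth–Emmons reaction; it sets out from 13 and comes back at 18. CBr4 and PPh3 (CH2Cl2, −20 °C, Appel reaction) should convert only the primary allylic alcohol into (1R,2R)-1-[(1E,3E)-5-bromo-3-methylpenta-1,3-dien-1-yl]-2,6,6-trimethylcyclohexane-1,2-diol F10. NaP(O)(OEt)2 (THF, 0 °C, Michaelis–Becker reaction) should give diethyl {(2E,4E)-5-[(1R,2R)-1,2-dihydroxy-2,6,6-trimethylcyclohexyl]-3-methylpenta-2,4-dien-1-yl}phosphonate F11. NaHMDS (3.2 equiv, THF, −78 → 0 °C) and excess 15 should give 18 directly with E selectivity.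

**Further compounds**

F1 | step 5 | (2R)-N-methoxy-N,2-dimethyl-2-(triethylsilyloxy)pent-4-enamide | C=CC[C@@](C)(O[Si](CC)(CC)CC)C(=O)N(C)OC
F2 | step 5 | (4R)-2,4-dimethyl-4-(triethylsilyloxy)hept-6-en-3-one | C=CC[C@@](C)(O[Si](CC)(CC)CC)C(=O)C(C)C
F3 | step 5 | (4R)-7-hydroxy-2,4-dimethyl-4-(triethylsilyloxy)heptan-3-one | OCCC[C@@](C)(O[Si](CC)(CC)CC)C(=O)C(C)C
F4 | step 5 | (4R)-7-iodo-2,4-dimethyl-4-(triethylsilyloxy)heptan-3-one | ICCC[C@@](C)(O[Si](CC)(CC)CC)C(=O)C(C)C
F5 | step 5 | (2R)-2,6,6-trimethyl-2-(triethylsilyloxy)cyclohexan-1-one | O=C1C(C)(C)CCC[C@@]1(C)O[Si](CC)(CC)CC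
F6 | step 6 | tert-butyldimethyl{[(2E)-3-methylpent-2-en-4-yn-1-yl]oxy}silane | C#C/C(C)=C/CO[Si](C)(C)C(C)(C)C
F7 | step 6 | [(3E)-5-(tert-butyldimethylsilyloxy)-3-methylpent-3-en-1-yn-1-yl]titanium triisopropoxide | CC(C)O[Ti](OC(C)C)(OC(C)C)C#C/C(C)=C/CO[Si](C)(C)C(C)(C)C
F8 | step 6 | tethered titanate (alkynyl)(diisopropoxy)titanium alkoxide of 9 | CC(C)O[Ti](OC(C)C)(O[C@]1(C)CCCC(C)(C)C1=O)C#C/C(C)=C/CO[Si](C)(C)C(C)(C)C
F9 | step 6 | (1S,2R)-1-[(3E)-5-(tert-butyldimethylsilyloxy)-3-methylpent-3-en-1-yn-1-yl]-2,6,6-trimethylcyclohexane-1,2-diol | CC(C)(C)[Si](C)(C)OC/C=C(C)/C#C[C@@]1(O)C(C)(C)CCC[C@@]1(C)O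
F10 | step 8 | (1R,2R)-1-[(1E,3E)-5-bromo-3-methylpenta-1,3-dien-1-yl]-2,6,6-trimethylcyclohexane-1,2-diol | BrC/C=C(C)/C=C/[C@@]1(O)C(C)(C)CCC[C@@]1(C)O
F11 | step 8 | diethyl {(2E,4E)-5-[(1R,2R)-1,2-dihydroxy-2,6,6-trimethylcyclohexyl]-3-methylpenta-2,4-dien-1-yl}phosphonate | CCOP(=O)(OCC)C/C=C(C)/C=C/[C@@]1(O)C(C)(C)CCC[C@@]1(C)O
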